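**Plan**
1. The retrosynthesis first cuts the benzofuran (O1–C2 and C3–C3a: ortho-iodophenol plus terminal alkyne), then the chromene O1–C2 bond together with C4–C4a (phenol plus 3-methylbut-2-enal), then the alkenyl–alkynyl bond, and last the aryl–C(sp3) bond at the stereocentre.
2. Enabling feature: the 2H-pyran ring of the chromene is a closed 1-oxatriene made of the ring oxygen, the arene bond C8a=C4a, the C4=C3 alkene and C2(CH3)2. Retro-oxa-6π opening of O1–C2 gives an ortho-quinone methide that is the dehydration product of a 3-methoxyphenol and 3-methylbut-2-enal, the species through which ortho-prenylphenols are thought to become 2,2-dimethylchromenes in nature.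
3. Forward order: aryl Grignard plus chiral propargylic phosphate, methyl alkyne, hydrozirconation/iodination, Sonogashira enyne, double desilylation, chromene ring (key step), benzofuran ring last.
4. Stereochemistry: the single stereocentre comes from commercial (R)-4-(trimethylsilyl)but-3-yn-2-ol by one SN2 inversion. The E alkene comes from syn-hydrozirconation and is retained in both couplings.

Key step: step 9

Remark: iodination of 2,4-dihydroxyacetophenone with ICl is assumed to take place at C5 (ortho to the free 4-OH, para to the chelated 2-OH), the less hindered of the two activated positions.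

**Step 1**
Reactants: 1 4-bromo-3-methoxyphenol
Product: 2 (4-bromo-3-methoxyphenoxy)triisopropylsilane
Conditions: TIPSCl, imidazole, DMF, rt
Reagents that add atoms: triisopropylsilyl chloride, CC(C)[Si](Cl)(C(C)C)C(C)C
Why: Silylation of a phenol with a trialkylsilyl chloride and imidazole; the bulky silyl ether should survive Grignard formation, carbonate in methanol, n-BuLi, Cp2Zr(H)Cl and Pd/Cu coupling and is removed later with fluoride.

**Step 2**
Reactants: 3 (R)-4-(trimethylsilyl)but-3-yn-2-ol
Product: 4 diethyl (R)-[4-(trimethylsilyl)but-3-yn-2-yl] phosphate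
Conditions: ClP(O)(OEt)2, pyridine, DMAP (cat.), CH2Cl2, 0 °C → rt
Reagents that add atoms: diethyl chlorophosphate, CCOP(=O)(Cl)OCC
Why: O-Phosphorylation of a secondary propargylic alcohol installs the leaving group without touching the C–O stereocentre, so the R configuration of 3 is kept.

**Step 3**
Reactants: 2 (4-bromo-3-methoxyphenoxy)triisopropylsilane, 4 diethyl (R)-[4-(trimethylsilyl)but-3-yn-2-yl] phosphate
Product: 6 (R)-triisopropyl{3-methoxy-4-[4-(trimethylsilyl)but-3-yn-2-yl]phenoxy}silane, via arylmagnesium bromide 5 (not isolated)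
Conditions: 2 (2 equiv), Mg, THF, 50 °C; then 4, Cu(acac)2 (10 mol %), THF, −20 → 0 °C
Reagents that add atoms: none
Why: Grignard formation followed by copper-catalysed propargylic substitution of a secondary phosphate by an arylmagnesium reagent, which should proceed by anti-SN2 displacement at the carbinol carbon (the trimethylsilyl group shields the alkyne terminus against SN2′ allene formation), so the stereocentre of the target is set here by inversion of the chiral-pool centre; the descriptor stays R only because the silylalkynyl group outranks the aryl group.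

**Step 4**
Reactants: 6 (R)-triisopropyl{3-methoxy-4-[4-(trimethylsilyl)but-3-yn-2-yl]phenoxy}silane
Product: 7 (S)-[4-(but-3-yn-2-yl)-3-methoxyphenoxy]triisopropylsilane
Conditions: K2CO3 (cat.), MeOH/THF, 0 °C → rt
Reagents that add atoms: none
Why: Base-catalysed methanolysis (protodesilylation) of the alkynyl C–Si bond; the aryl silyl ether and the benzylic, propargylic C–H stereocentre should be untouched under these mild conditions (the descriptor becomes S by a priority change only, the spatial arrangement is the same).

**Step 5**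
Reactants: 7 (S)-[4-(but-3-yn-2-yl)-3-methoxyphenoxy]triisopropylsilane
Product: 9 (S)-triisopropyl[3-methoxy-4-(pent-3-yn-2-yl)phenoxy]silane, via lithium acetylide 8 (not isolated)
Conditions: n-BuLi (1.05 equiv), THF, −78 °C; MeI, −78 °C → rt
Reagents that add atoms: iodomethane, CI
Why: Deprotonation of the terminal alkyne, which is far more acidic than the benzylic C–H so that one equivalent of base at low temperature should leave the stereocentre alone, followed by SN2 alkylation of the acetylide with MeI.

**Step 6**
Reactants: 9 (S)-triisopropyl[3-methoxy-4-(pent-3-yn-2-yl)phenoxy]silane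
Product: 11 {4-[(2S,3E)-4-iodopent-3-en-2-yl]-3-methoxyphenoxy}triisopropylsilane, via alkenylzirconocene chloride 10 (not isolated)
Conditions: Cp2Zr(H)Cl (2 equiv), THF, rt → 45 °C; then I2, THF, 0 °C
Reagents that add atoms: iodine, II
Why: Hydrozirconation (syn addition of Zr–H) of the internal alkyne under equilibrating conditions with excess reagent should place zirconium on the less hindered methyl-bearing carbon, and iodinolysis of the C–Zr bond with retention fixes the E trisubstituted alkene (iodine trans to the carbon that bears the stereocentre, methyl cis).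

**Step 7**
Reactants: 11 {4-[(2S,3E)-4-iodopent-3-en-2-yl]-3-methoxyphenoxy}triisopropylsilane, 12 ethynyltrimethylsilane
Product: 13 triisopropyl{3-methoxy-4-[(2S,3E)-4-methyl-6-(trimethylsilyl)hex-3-en-5-yn-2-yl]phenoxy}silane
Conditions: Pd(PPh3)2Cl2 (cat.), CuI (cat.), Et3N, THF, rt
Reagents that add atoms: none
Why: Sonogashira coupling of the alkenyl iodide with retention of the double-bond geometry brings in the two alkyne carbons that become C2 and C3 of the benzofuran.

**Step 8**
Reactants: 13 triisopropyl{3-methoxy-4-[(2S,3E)-4-methyl-6-(trimethylsilyl)hex-3-en-5-yn-2-yl]phenoxy}silane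
Product: 14 3-methoxy-4-[(2S,3E)-4-methylhex-3-en-5-yn-2-yl]phenol
Conditions: TBAF, THF, 0 °C → rt; aq. NH4Cl
Reagents that add atoms: none
Why: Fluoride-mediated desilylation cleaves the alkynyl C–Si and the aryl O–Si bonds in one operation and unmasks both the terminal alkyne and the phenol needed for the key step.

**Step 9**
Reactants: 14 3-methoxy-4-[(2S,3E)-4-methylhex-3-en-5-yn-2-yl]phenol, 15 3-methylbut-2-enal
Product: 18 7-methoxy-2,2-dimethyl-6-[(2S,3E)-4-methylhex-3-en-5-yn-2-yl]-2H-chromene, via benzodioxaborin 16 (not isolated), via ortho-quinone methide 17 (not isolated)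
Conditions: PhB(OH)2 (1.1 equiv), EtCO2H (cat.), toluene, reflux, Dean–Stark
Reagents that add atoms: none
Why: Phenylboronic acid esterifies the phenol of 14 and delivers the aldehyde carbon of 15 to the free ortho carbon (C6 of the phenol) through a six-membered boron-bridged transition state, giving the 4H-1,3,2-benzodioxaborin 16 as a temporary ring; at reflux 16 loses PhB=O (collected as the boroxine) in a retro-[4+2] step to the ortho-quinone methide 17, whose 1-oxatriene O=C–C=CH–CH=C(CH3)2 closes by thermal disrotatory oxa-6π electrocyclisation, forming the O–C(CH3)2 bond and restoring the arene. The closest known reaction type is the phenylboronic acid-mediated condensation of electron-rich phenols with 3-methylbut-2-enal to 2,2-dimethyl-2H-chromenes, a formal [3+3] annulation that mirrors the ortho-quinone methide electrocyclisation by which prenylated phenols are thought to give chromenes in nature. The single ring closed, the 2H-pyran, forms in the 6π-electrocyclic mode and not by a polar 6-endo attack, so the cis C3=C4 alkene of the pyran is delivered automatically. No new stereocentre arises because the pyran C2 carries two methyl groups (the C4 centre of 16 is destroyed again on the way to 17), and the existing benzylic stereocentre lies outside the reacting array and has no ionisable substituent. The step needs ortho-regioselectivity for phenol carbon C6 over C2 and chemoselectivity for the phenol over the enyne: C6 is para to the methoxy group and unhindered, whereas C2 is flanked by OH and by a methoxy group that the branched side chain at C4 forces to lean over C2, and the terminal enyne has no reaction channel with a boronic acid or a weak carboxylic acid at this temperature.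

**Step 10**
Reactants: 19 1-(2,4-dihydroxyphenyl)ethanone
Product: 20 1-(2,4-dihydroxy-5-iodophenyl)ethanone
Conditions: ICl, AcOH, rt
Reagents that add atoms: iodine monochloride, ClI
Why: Electrophilic aromatic iodination of the resorcinol-type ring at C5, ortho to the free 4-OH and para to the chelated 2-OH and less hindered than C3.

**Step 11**
Reactants: 18 7-methoxy-2,2-dimethyl-6-[(2S,3E)-4-methylhex-3-en-5-yn-2-yl]-2H-chromene, 20 1-(2,4-dihydroxy-5-iodophenyl)ethanone
Product: 22 1-{6-hydroxy-2-[(2E,4S)-4-(7-methoxy-2,2-dimethyl-2H-chromen-6-yl)pent-2-en-2-yl]-1-benzofuran-5-yl}ethan-1-one, via ortho-alkynylphenol 21 (not isolated)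
Conditions: Pd(PPh3)2Cl2 (cat.), CuI (cat.), Et3N, DMF, 60 °C, degassed
Reagents that add atoms: none
Why: Sonogashira coupling of the ortho-iodophenol with the terminal enyne, followed in the same pot by metal-promoted 5-endo-dig cyclisation of the adjacent 4-OH onto the alkyne (benzofuran annulation); the chelated 2-OH, the acetyl group, the chromene and the stereocentre should be spectators and the E geometry is retained.

**Compound list**
1 | 4-bromo-3-methoxyphenol | COc1cc(O)ccc1Br | starting material
2 | (4-bromo-3-methoxyphenoxy)triisopropylsilane | COc1cc(O[Si](C(C)C)(C(C)C)C(C)C)ccc1Br | intermediate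
3 | (R)-4-(trimethylsilyl)but-3-yn-2-ol | C[C@@H](O)C#C[Si](C)(C)C | starting material
4 | diethyl (R)-[4-(trimethylsilyl)but-3-yn-2-yl] phosphate | CCOP(=O)(OCC)O[C@H](C)C#C[Si](C)(C)C | intermediate
5 | [2-methoxy-4-(triisopropylsilyloxy)phenyl]magnesium bromide | COc1cc(O[Si](C(C)C)(C(C)C)C(C)C)ccc1[Mg]Br | intermediate (not isolated)
6 | (R)-triisopropyl{3-methoxy-4-[4-(trimethylsilyl)but-3-yn-2-yl]phenoxy}silane | COc1cc(O[Si](C(C)C)(C(C)C)C(C)C)ccc1[C@@H](C)C#C[Si](C)(C)C | intermediate
7 | (S)-[4-(but-3-yn-2-yl)-3-methoxyphenoxy]triisopropylsilane | COc1cc(O[Si](C(C)C)(C(C)C)C(C)C)ccc1[C@@H](C)C#C | intermediate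
8 | lithium (S)-3-[2-methoxy-4-(triisopropylsilyloxy)phenyl]but-1-yn-1-ide | COc1cc(O[Si](C(C)C)(C(C)C)C(C)C)ccc1[C@@H](C)C#C[Li] | intermediate (not isolated)
9 | (S)-triisopropyl[3-methoxy-4-(pent-3-yn-2-yl)phenoxy]silane | COc1cc(O[Si](C(C)C)(C(C)C)C(C)C)ccc1[C@@H](C)C#CC | intermediate
10 | chlorobis(cyclopentadienyl){(2E,4S)-4-[2-methoxy-4-(triisopropylsilyloxy)phenyl]pent-2-en-2-yl}zirconium (cyclopentadienyl rings drawn sigma-bonded) | COc1cc(O[Si](C(C)C)(C(C)C)C(C)C)ccc1[C@@H](C)/C=C(\C)[Zr](Cl)(C1C=CC=C1)C1C=CC=C1 | intermediate (not isolated)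
11 | {4-[(2S,3E)-4-iodopent-3-en-2-yl]-3-methoxyphenoxy}triisopropylsilane | COc1cc(O[Si](C(C)C)(C(C)C)C(C)C)ccc1[C@@H](C)/C=C(\C)I | intermediate
12 | ethynyltrimethylsilane | C#C[Si](C)(C)C | starting material
13 | triisopropyl{3-methoxy-4-[(2S,3E)-4-methyl-6-(trimethylsilyl)hex-3-en-5-yn-2-yl]phenoxy}silane | COc1cc(O[Si](C(C)C)(C(C)C)C(C)C)ccc1[C@@H](C)/C=C(\C)C#C[Si](C)(C)C | intermediate
14 | 3-methoxy-4-[(2S,3E)-4-methylhex-3-en-5-yn-2-yl]phenol | COc1cc(O)ccc1[C@@H](C)/C=C(\C)C#C | intermediate
15 | 3-methylbut-2-enal | CC(C)=CC=O | starting material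
16 | 7-methoxy-6-[(2S,3E)-4-methylhex-3-en-5-yn-2-yl]-4-(2-methylprop-1-en-1-yl)-2-phenyl-4H-1,3,2-benzodioxaborinine (both C4 epimers) | COc1cc2OB(c3ccccc3)OC(C=C(C)C)c2cc1[C@@H](C)/C=C(\C)C#C | intermediate (not isolated)
17 | 3-methoxy-6-(3-methylbut-2-en-1-ylidene)-4-[(2S,3E)-4-methylhex-3-en-5-yn-2-yl]cyclohexa-2,4-dien-1-one | COC1=CC(=O)C(=CC=C(C)C)C=C1[C@@H](C)/C=C(\C)C#C | intermediate (not isolated)
18 | 7-methoxy-2,2-dimethyl-6-[(2S,3E)-4-methylhex-3-en-5-yn-2-yl]-2H-chromene | COc1cc2OC(C)(C)C=Cc2cc1[C@@H](C)/C=C(\C)C#C | intermediate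
19 | 1-(2,4-dihydroxyphenyl)ethanone | CC(=O)c1ccc(O)cc1O | starting material
20 | 1-(2,4-dihydroxy-5-iodophenyl)ethanone | CC(=O)c1cc(I)c(O)cc1O | intermediate
21 | 1-{2,4-dihydroxy-5-[(3E,5S)-5-(7-methoxy-2,2-dimethyl-2H-chromen-6-yl)-3-methylhex-3-en-1-yn-1-yl]phenyl}ethanone | COc1cc2OC(C)(C)C=Cc2cc1[C@@H](C)/C=C(\C)C#Cc1cc(C(C)=O)c(O)cc1O | intermediate (not isolated)
22 | 1-{6-hydroxy-2-[(2E,4S)-4-(7-methoxy-2,2-dimethyl-2H-chromen-6-yl)pent-2-en-2-yl]-1-benzofuran-5-yl}ethan-1-one | COc1cc2c(cc1[C@@H](C)/C=C(\C)c1cc3cc(C(C)=O)c(O)cc3o1)C=CC(C)(C)O2 | target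

**Totals**
Total step count: 11. Longest linear sequence: 9 steps (1, 3, 4, 5, 6, 7, 8, 9, 11, counted from compound 1); steps 2 and 10 are side branches.

**Steps most likely to fail**

Step 3. What may go wrong: SN2′ attack at the silylated alkyne terminus giving an allene, attack of the Grignard reagent at phosphorus, or partial ionisation of the propargylic phosphate that erodes the enantiomeric purity. The fallback replaces substrate control by catalyst control, a stereoconvergent nickel-catalysed Negishi arylation of a racemic propargylic bromide. It sets out from 2: bromine–lithium exchange and a B(OMe)3 quench give [2-methoxy-4-(triisopropylsilyloxy)phenyl]boronic acid F1, which with Et2Zn gives ethyl[2-methoxy-4-(triisopropylsilyloxy)phenyl]zinc F2. Racemic (3-bromobut-1-yn-1-yl)trimethylsilane F3, made from racemic 4-(trimethylsilyl)but-3-yn-2-ol with PPh3 and CBr4, is then coupled with F2 using NiCl2·glyme and an enantiopure indanyl-pybox ligand in glyme at −20 °C; the ligand antipode that delivers the R product would be chosen in a test reaction. The fallback comes back to the route at 6.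

Step 6. What may go wrong: incomplete regiocontrol of the Zr–H addition (zirconium ending on the carbon next to the stereocentre), or equilibration that is too slow at a temperature the substrate tolerates. The fallback changes the metal and the mode of addition. It sets out from 9: copper-catalysed syn-borylcupration and protonation (B2pin2, CuCl, phosphine, NaOt-Bu, MeOH, THF) should place boron on the less hindered methyl-bearing carbon and give 2-{(2Z,4S)-4-[2-methoxy-4-(triisopropylsilyloxy)phenyl]pent-2-en-2-yl}-4,4,5,5-tetramethyl-1,3,2-dioxaborolane F4. Suzuki–Miyaura coupling of F4 with (bromoethynyl)trimethylsilane (Pd(dppf)Cl2, Cs2CO3, THF) with retention of geometry then comes back to the route at 13, bypassing 11.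

Step 9. What may go wrong: ortho attack at the carbon between the two oxygens, stalling at the benzodioxaborin stage, or acid-promoted oligomerisation of the enyne or of the chromene alkene. The fallback reaches the same ortho-quinone methide by a sigmatropic route without acid or aldehyde. It sets out from 14: O-alkylation with 3-chloro-3-methylbut-1-yne (CuCl2·2H2O cat., DBU, MeCN, 0 °C) gives 2-methoxy-1-[(2S,3E)-4-methylhex-3-en-5-yn-2-yl]-4-[(2-methylbut-3-yn-2-yl)oxy]benzene F5. Heating F5 in xylene at 140 °C should bring about aromatic Claisen rearrangement to 5-methoxy-2-(3-methylbuta-1,2-dien-1-yl)-4-[(2S,3E)-4-methylhex-3-en-5-yn-2-yl]phenol F6, a 1,5-hydrogen shift to 17 and oxa-6π closure, coming back to the route at 18.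

**Further compounds**
F1 | step 3 | [2-methoxy-4-(triisopropylsilyloxy)phenyl]boronic acid | COc1cc(O[Si](C(C)C)(C(C)C)C(C)C)ccc1B(O)O
F2 | step 3 | ethyl[2-methoxy-4-(triisopropylsilyloxy)phenyl]zinc | CC[Zn]c1ccc(O[Si](C(C)C)(C(C)C)C(C)C)cc1OC
F3 | step 3 | racemic (3-bromobut-1-yn-1-yl)trimethylsilane | CC(Br)C#C[Si](C)(C)C
F4 | step 6 | 2-{(2Z,4S)-4-[2-methoxy-4-(triisopropylsilyloxy)phenyl]pent-2-en-2-yl}-4,4,5,5-tetramethyl-1,3,2-dioxaborolane | COc1cc(O[Si](C(C)C)(C(C)C)C(C)C)ccc1[C@@H](C)/C=C(\C)B1OC(C)(C)C(C)(C)O1
F5 | step 9 | 2-methoxy-1-[(2S,3E)-4-methylhex-3-en-5-yn-2-yl]-4-[(2-methylbut-3-yn-2-yl)oxy]benzene | COc1cc(OC(C)(C)C#C)ccc1[C@@H](C)/C=C(\C)C#C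
F6 | step 9 | 5-methoxy-2-(3-methylbuta-1,2-dien-1-yl)-4-[(2S,3E)-4-methylhex-3-en-5-yn-2-yl]phenol | COc1cc(O)c(C=C=C(C)C)cc1[C@@H](C)/C=C(\C)C#C
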